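Ring A is disconnected at C1–C10 and C2–C3, which leaves a two-carbon unit (C1–C2) and a ring B cyclohexenone whose C5 stereocentre and C4 appendage are those of (R)-carvone, the isopropenyl group being oxidised to an acrylate (C3=C4–C19). The key step exploits the fact that C10 is α to the C9 carbonyl of ring B and C3 is β to the C19 ester: the C10 enolate adds to phenyl vinyl sulfone, the sulfonyl carbanion closes ring A on the acrylate, and MeI traps the C4 enolate, setting C10 and C4 in one operation. Desulfonylation with enone reduction and triflation, B-alkyl Suzuki coupling and acetylation finish the route.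

Key step: step 6

Remark on numbering: labdane numbers are used throughout, also for the carvone-derived monocycles (ring A = C1–C5, C10; ring B = C5–C10; C18 = 4α-methyl, C19 = ester carbon on C4, C20 = methyl on C10, side chain C11–C16 on C9). The target is methyl 15-acetoxylabda-8,13E-dien-19-oate (4S,5R,10S).
Remark on the chemistry: compounds 3–7 are expected as C10 epimer mixtures (trans drawn); this centre becomes planar again in step 6, so the mixture is carried forward.

Step 1
Reactants: 1 (R)-(−)-carvone
Product: 3 (5R,6S)-2,6-dimethyl-5-(prop-1-en-2-yl)cyclohex-2-en-1-one (6-methylcarvone; trans isomer drawn), via carvone lithium dienolate 2 (not isolated)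
Conditions: LDA (lithium diisopropylamide), THF, −78 °C; then MeI, −78 → 0 °C
Reagents that add atoms: methyl iodide, CI
Why: Kinetic α′-deprotonation of the cross-conjugated enone and C-methylation of the dienolate (enolate alkylation) should give the 6-methyl ketone, mainly trans by approach anti to the isopropenyl group, and the configuration of this centre is immaterial because it is planarised again in step 6.

Step 2
Reactants: 3 6-methylcarvone
Product: 4 (5R,6S)-5-(3-chloroprop-1-en-2-yl)-2,6-dimethylcyclohex-2-en-1-one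
Conditions: Ca(OCl)2, solid CO2, CH2Cl2/H2O, 0 °C
Reagents that add atoms: calcium hypochlorite, [Ca+2].[O-]Cl.[O-]Cl
Why: Ene-type chlorination by HOCl generated in the flask should attack only the electron-rich 1,1-disubstituted alkene and give the transposed primary allylic chloride, the electron-poor enone being inert.

Step 3
Reactants: 4 allylic chloride
Product: 5 2-[(1R,2S)-2,4-dimethyl-3-oxocyclohex-4-en-1-yl]prop-2-enal
Conditions: N-methylmorpholine N-oxide (4 equiv), NaI (0.2 equiv), MeCN, 45 °C
Reagents that add atoms: N-methylmorpholine N-oxide, C[N+]1([O-])CCOCC1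
Why: Kornblum-type oxidation, in which the N-oxide oxygen displaces the allylic halide and the alkoxyammonium salt collapses with loss of the amine, should give the 2-substituted acrolein without touching the ring enone.

Step 4
Reactants: 5 enal
Product: 6 2-[(1R,2S)-2,4-dimethyl-3-oxocyclohex-4-en-1-yl]prop-2-enoic acid
Conditions: NaClO2, NaH2PO4, 2-methyl-2-butene, t-BuOH/H2O, 0 °C → rt
Reagents that add atoms: sodium chlorite, [Na+].[O-]Cl=O
Why: Pinnick oxidation converts conjugated aldehydes, α-methylene aldehydes included, into the acids under buffered conditions while the alkene scavenger protects both C=C bonds from HOCl.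

Step 5
Reactants: 6 acrylic acid
Product: 7 methyl 2-[(1R,2S)-2,4-dimethyl-3-oxocyclohex-4-en-1-yl]prop-2-enoate
Conditions: MeI, K2CO3, DMF, rt
Reagents that add atoms: methyl iodide, CI
Why: O-alkylation of the potassium carboxylate (SN2 esterification) should give the methyl ester under conditions too weakly basic to C-alkylate the ketone or isomerise the α-methylene unit.

Step 6
Reactants: 7 methyl 2-[(1R,2S)-2,4-dimethyl-3-oxocyclohex-4-en-1-yl]prop-2-enoate; 8 phenyl vinyl sulfone
Product: 12 methyl (1S,3R,4aS,8aR)-1,4a,6-trimethyl-5-oxo-3-(phenylsulfonyl)-1,2,3,4,4a,5,8,8a-octahydronaphthalene-1-carboxylate, via lithium dienolate 9 (not isolated), via sulfonyl carbanion 10 (not isolated), via ester enolate 11 (not isolated)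
Conditions: LiTMP (lithium 2,2,6,6-tetramethylpiperidide, 1.05 equiv), THF, −78 °C; 8, −78 → −30 °C; then MeI (5 equiv), DMPU, −78 → 0 °C
Reagents that add atoms: methyl iodide, CI
Why: LiTMP removes the α′ proton at C10 to give cross-conjugated dienolate 9, which adds to phenyl vinyl sulfone from the face anti to the C5 substituent (C1–C10 bond), and the α-sulfonyl carbanion 10 then adds to the CH2 terminus of the tethered acrylate (C2–C3 bond) to give ester enolate 11, which MeI methylates at C4. The closest known reaction type is the Michael–Michael ring closure (anionic [4+2] annulation of an enolate, a vinyl sulfone and a tethered acrylate) with alkylative trapping of the terminal enolate. Ring A closes in the 6-endo-trig mode through a chair-like transition state in which the C10–C1 and C5–C4 bonds are both equatorial, which gives the trans-decalin. C10 is controlled by the adjacent carvone-derived C5 centre, C4 by the axial C10 methyl group, which shields the β face so that MeI enters equatorially (α) and leaves the ester axial (β), and C2 should carry the sulfonyl group equatorially but is erased in step 7. The selectivity needed is attack of carbanion 10 on acrylate carbon C3 and not on enone carbon C7 (bridged bicyclo[2.2.2]octanone) nor proton transfer; the unhindered acrylate terminus, reachable from the diequatorial conformer, should react faster than the β-carbon of the trisubstituted enone, which demands a diaxial boat-like arrangement. A hindered amide base is used so that no amine adds to the acrylate.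

Step 7
Reactants: 12 sulfonyl enone ester
Product: 14 methyl (1S,4aS,8aR)-1,4a,6-trimethyl-5-{[(trifluoromethyl)sulfonyl]oxy}-1,2,3,4,4a,7,8,8a-octahydronaphthalene-1-carboxylate, via lithium enolate 13 (not isolated)
Conditions: Li (6 equiv), NH3(l)/THF, t-BuOH (1 equiv), −78 °C, short contact; isoprene; NH3 evaporated; then PhNTf2 (2 equiv), THF, 0 °C → rt
Reagents that add atoms: N-phenylbis(trifluoromethanesulfonimide), O=S(=O)(N(c1ccccc1)S(=O)(=O)C(F)(F)F)C(F)(F)F
Why: Dissolving-metal reduction should convert the enone into the C8=C9 lithium enolate (the only enolate possible, since C10 is quaternary) and cleave the C2–S bond of the alkyl aryl sulfone, and O-triflation of the enolate then fixes the tetrasubstituted C8=C9 alkene as its enol triflate while the hindered C19 ester survives the short cold exposure.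

Step 8
Reactants: 15 (2E)-3-methylpent-2-en-4-yn-1-ol
Product: 16 (2E)-3-methylpenta-2,4-dien-1-ol
Conditions: H2 (1 atm), Pd/CaCO3 poisoned with Pb(OAc)2, quinoline, EtOAc, rt, stopped after one equivalent of H2
Reagents that add atoms: none
Why: Semi-hydrogenation over poisoned palladium reduces the terminal alkyne to the vinyl group and should stop there, leaving the trisubstituted E-alkene unchanged.

Step 9
Reactants: 14 enol triflate; 16 (2E)-3-methylpenta-2,4-dien-1-ol
Product: 18 methyl (1S,4aS,8aR)-5-[(3E)-5-hydroxy-3-methylpent-3-en-1-yl]-1,4a,6-trimethyl-1,2,3,4,4a,7,8,8a-octahydronaphthalene-1-carboxylate, via bis-borane 17 (not isolated)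
Conditions: 16, 9-BBN (2.2 equiv), THF, 0 °C → rt; then 14, Pd(dppf)Cl2 (10 mol %), AsPh3 (10 mol %), 3 M aq K3PO4, DMF, 60 °C
Reagents that add atoms: none
Why: 9-BBN caps the hydroxyl as a borinate and adds anti-Markovnikov to the monosubstituted terminus of the diene, and B-alkyl Suzuki–Miyaura coupling of this primary alkylborane with the enol triflate forms the C9–C11 bond with both alkene geometries retained.

Step 10
Reactants: 18 allylic alcohol
Product: 19 methyl (1S,4aS,8aR)-5-[(3E)-5-acetoxy-3-methylpent-3-en-1-yl]-1,4a,6-trimethyl-1,2,3,4,4a,7,8,8a-octahydronaphthalene-1-carboxylate (target)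
Conditions: Ac2O, pyridine, DMAP (cat.), CH2Cl2, 0 °C → rt
Reagents that add atoms: acetic anhydride, CC(=O)OC(C)=O
Why: DMAP-catalysed acylation of the primary allylic alcohol gives the acetate, the hindered tertiary C19 methyl ester being inert.

Compound list
1 | (R)-(−)-carvone | C=C(C)[C@@H]1CC=C(C)C(=O)C1 | starting material
2 | carvone lithium dienolate, lithium (3R)-6-methyl-3-(prop-1-en-2-yl)cyclohexa-1,5-dien-1-olate | C=C(C)[C@@H]1CC=C(C)C(O[Li])=C1 | intermediate (not isolated)
3 | (5R,6S)-2,6-dimethyl-5-(prop-1-en-2-yl)cyclohex-2-en-1-one (trans drawn, C6 epimer present) | C=C(C)[C@@H]1CC=C(C)C(=O)[C@H]1C | intermediate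
4 | (5R,6S)-5-(3-chloroprop-1-en-2-yl)-2,6-dimethylcyclohex-2-en-1-one | C=C(CCl)[C@@H]1CC=C(C)C(=O)[C@H]1C | intermediate
5 | 2-[(1R,2S)-2,4-dimethyl-3-oxocyclohex-4-en-1-yl]prop-2-enal | C=C(C=O)[C@@H]1CC=C(C)C(=O)[C@H]1C | intermediate
6 | 2-[(1R,2S)-2,4-dimethyl-3-oxocyclohex-4-en-1-yl]prop-2-enoic acid | C=C(C(=O)O)[C@@H]1CC=C(C)C(=O)[C@H]1C | intermediate
7 | methyl 2-[(1R,2S)-2,4-dimethyl-3-oxocyclohex-4-en-1-yl]prop-2-enoate | C=C(C(=O)OC)[C@@H]1CC=C(C)C(=O)[C@H]1C | intermediate
8 | phenyl vinyl sulfone | C=CS(=O)(=O)c1ccccc1 | starting material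
9 | lithium dienolate of 7 (C9–OLi, C9=C10, C7=C8; 5R) | C=C(C(=O)OC)[C@@H]1CC=C(C)C(O[Li])=C1C | intermediate (not isolated)
10 | methyl 2-[(1R,2S)-2-[2-lithio-2-(phenylsulfonyl)ethyl]-2,4-dimethyl-3-oxocyclohex-4-en-1-yl]prop-2-enoate (C1 trans to the C5 substituent, C10 methyl cis) | C=C(C(=O)OC)[C@@H]1CC=C(C)C(=O)[C@@]1(C)CC([Li])S(=O)(=O)c1ccccc1 | intermediate (not isolated)
11 | lithium ester enolate at C4 of the trans-decalin (2α-phenylsulfonyl, 5α-H, 10β-methyl) | COC(O[Li])=C1C[C@H](S(=O)(=O)c3ccccc3)C[C@]2(C)C(=O)C(C)=CC[C@@H]12 | intermediate (not isolated)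
12 | methyl (1S,3R,4aS,8aR)-1,4a,6-trimethyl-5-oxo-3-(phenylsulfonyl)-1,2,3,4,4a,5,8,8a-octahydronaphthalene-1-carboxylate (4α-Me, 4β-CO2Me, 2α-SO2Ph, 5α-H, 10β-Me) | COC(=O)[C@@]1(C)C[C@H](S(=O)(=O)c3ccccc3)C[C@]2(C)C(=O)C(C)=CC[C@@H]12 | intermediate
13 | lithium C8=C9 enolate of methyl (1S,4aS,8aR)-1,4a,6-trimethyl-5-oxodecahydronaphthalene-1-carboxylate | COC(=O)[C@@]1(C)CCC[C@]2(C)C(O[Li])=C(C)CC[C@@H]12 | intermediate (not isolated)
14 | methyl (1S,4aS,8aR)-1,4a,6-trimethyl-5-{[(trifluoromethyl)sulfonyl]oxy}-1,2,3,4,4a,7,8,8a-octahydronaphthalene-1-carboxylate | COC(=O)[C@@]1(C)CCC[C@]2(C)C(OS(=O)(=O)C(F)(F)F)=C(C)CC[C@@H]12 | intermediate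
15 | (2E)-3-methylpent-2-en-4-yn-1-ol | C#C/C(C)=C/CO | starting material
16 | (2E)-3-methylpenta-2,4-dien-1-ol | C=C/C(C)=C/CO | intermediate
17 | 9-[(3E)-5-(9-borabicyclo[3.3.1]nonan-9-yloxy)-3-methylpent-3-en-1-yl]-9-borabicyclo[3.3.1]nonane | B1(CC/C(C)=C/COB3C4CCCC3CCC4)C2CCCC1CCC2 | intermediate (not isolated)
18 | methyl (1S,4aS,8aR)-5-[(3E)-5-hydroxy-3-methylpent-3-en-1-yl]-1,4a,6-trimethyl-1,2,3,4,4a,7,8,8a-octahydronaphthalene-1-carboxylate | COC(=O)[C@@]1(C)CCC[C@]2(C)C(CC/C(C)=C/CO)=C(C)CC[C@@H]12 | intermediate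
19 | methyl (1S,4aS,8aR)-5-[(3E)-5-acetoxy-3-methylpent-3-en-1-yl]-1,4a,6-trimethyl-1,2,3,4,4a,7,8,8a-octahydronaphthalene-1-carboxylate | COC(=O)[C@@]1(C)CCC[C@]2(C)C(CC/C(C)=C/COC(C)=O)=C(C)CC[C@@H]12 | target

Total step count: 10. Longest linear sequence: 9 (steps 1–7, 9, 10).

Steps most likely to fail

Step 6. Carbanion 10 may close onto the ring enone (bridged bicycle) or be quenched by proton transfer from the γ-positions before ring A forms, and the acrylate may oligomerise under the basic conditions. The fallback sets out from 7 and returns at 14, making the two bonds in separate steps with a radical ring closure that strongly prefers the acrylate terminus. Dienolate 9 is C-alkylated with 2-bromoethyl trifluoromethanesulfonate (THF, −78 °C) to give methyl 2-[(1R,2S)-2-(2-bromoethyl)-2,4-dimethyl-3-oxocyclohex-4-en-1-yl]prop-2-enoate F1. Slow addition of Bu3SnH/AIBN in benzene at 80 °C generates the primary C2 radical, whose polarity-matched 6-endo addition to the acrylate CH2 should give the trans-decalin ester F2 (C4–H, epimers). Li/NH3 followed by PhNTf2 converts the enone into the enol triflate F3. LDA then MeI (THF/DMPU, −78 °C) methylates the C4 ester enolate from the α face to give 14.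

Step 7. Electron transfer may over-reduce the C19 ester or leave the C–S bond intact, and amide bases left after the reduction may consume the triflating agent. The fallback sets out from 12 and returns at 18, separating hydride conjugate reduction from a late, mild desulfonylation. LiBH(s-Bu)3 (THF, −78 °C) reduces the enone in the conjugate sense and PhNTf2 traps the enolate as the sulfonyl enol triflate F4. B-alkyl Suzuki coupling of F4 with bis-borane 17 under the conditions of step 9 gives the sulfonyl alcohol F5. Mg turnings in MeOH (50 °C) then cleave the sulfone reductively to give 18.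

Step 9. Oxidative addition and transmetalation at the tetrasubstituted enol triflate flanked by the quaternary C10 may be slow, so that protodeboronation or β-hydride elimination of the alkylborane wins. The fallback sets out from 14 and 15 and returns at 18, replacing the sp3 partner by an sp2 partner at the hindered carbon. Radical hydrostannation of 15 (Bu3SnH, AIBN, 80 °C) gives (2E,4E)-3-methyl-5-(tributylstannyl)penta-2,4-dien-1-ol F6. Stille coupling of F6 with 14 (Pd2(dba)3, AsPh3, LiCl, NMP, 60 °C) gives the triene alcohol F7. Diimide (2-nitrobenzenesulfonyl hydrazide, Et3N, CH2Cl2, rt) should reduce the trans-disubstituted C11=C12 alkene in preference to the tri- and tetrasubstituted ones and give 18.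

Further compounds
F1 | step 6 | methyl 2-[(1R,2S)-2-(2-bromoethyl)-2,4-dimethyl-3-oxocyclohex-4-en-1-yl]prop-2-enoate | C=C(C(=O)OC)[C@@H]1CC=C(C)C(=O)[C@@]1(C)CCBr
F2 | step 6 | methyl (4aS,8aS)-4a,6-dimethyl-5-oxo-1,2,3,4,4a,5,8,8a-octahydronaphthalene-1-carboxylate (C1 epimers; 5α-H, 10β-Me) | COC(=O)C1CCC[C@]2(C)C(=O)C(C)=CC[C@@H]12
F3 | step 6 | methyl (4aS,8aS)-4a,6-dimethyl-5-{[(trifluoromethyl)sulfonyl]oxy}-1,2,3,4,4a,7,8,8a-octahydronaphthalene-1-carboxylate (C1 epimers) | COC(=O)C1CCC[C@]2(C)C(OS(=O)(=O)C(F)(F)F)=C(C)CC[C@@H]12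
F4 | step 7 | methyl (1S,3R,4aS,8aR)-1,4a,6-trimethyl-3-(phenylsulfonyl)-5-{[(trifluoromethyl)sulfonyl]oxy}-1,2,3,4,4a,7,8,8a-octahydronaphthalene-1-carboxylate | COC(=O)[C@@]1(C)C[C@H](S(=O)(=O)c3ccccc3)C[C@]2(C)C(OS(=O)(=O)C(F)(F)F)=C(C)CC[C@@H]12
F5 | step 7 | methyl (1S,3R,4aS,8aR)-5-[(3E)-5-hydroxy-3-methylpent-3-en-1-yl]-1,4a,6-trimethyl-3-(phenylsulfonyl)-1,2,3,4,4a,7,8,8a-octahydronaphthalene-1-carboxylate | COC(=O)[C@@]1(C)C[C@H](S(=O)(=O)c3ccccc3)C[C@]2(C)C(CC/C(C)=C/CO)=C(C)CC[C@@H]12
F6 | step 9 | (2E,4E)-3-methyl-5-(tributylstannyl)penta-2,4-dien-1-ol | OC/C=C(C)/C=C/[Sn](CCCC)(CCCC)CCCC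
F7 | step 9 | methyl (1S,4aS,8aR)-5-[(1E,3E)-5-hydroxy-3-methylpenta-1,3-dien-1-yl]-1,4a,6-trimethyl-1,2,3,4,4a,7,8,8a-octahydronaphthalene-1-carboxylate | COC(=O)[C@@]1(C)CCC[C@]2(C)C(/C=C/C(C)=C/CO)=C(C)CC[C@@H]12
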